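The vessel is closed, stirred and held at one temperature, so the meeting asked what the Xp readings from three flasks say about a time that was not measured.

| flask | Xa | Xc | time |
|---|---|---|---|
| violet | 0.250 M | 0.00750 M |  |
| red | 0.500 M | 0.00750 M |  |
| amber | 0.250 M | 0.0220 M |  |
| grey | 0.250 M | 0.00750 M | 480 s |

- violet run (time / s: [Xp] / M): 8.4: 0.006; 26: 0.018; 49: 0.031; 78: 0.050; 110: 0.070; 150: 0.095; 190: 0.121
- red run (time / s: [Xp] / M): 8.4: 0.010; 26: 0.022; 49: 0.042; 78: 0.067; 110: 0.092; 150: 0.131; 190: 0.151
- amber run (time / s: [Xp] / M): 8.4: 0.014; 26: 0.048; 49: 0.086; 78: 0.131; 110: 0.171; 150: 0.210; 190: 0.233

(standard deviation of a reading: 0.003 M)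

- the exponent of [Xa] in the starting rate at the charge of the violet run (at the point where two percent of the Xa have become Xp) (one fixed amount of Xp, the same in the runs compared)
- the exponent of [Xc] in the starting rate at the charge of the violet run (at the point where two percent of the Xa have become Xp)
- Xp in the grey run at 480 s, as a share of the Xa charged

- Overall: Xa -> Xp, with Xc as catalyst.
- Constant volume, constant temperature.
- What is held in complexes is read along with the free species.
- An order is taken over about fifteen percent of the charge, up and down.

The secretary proposed working in logarithms. An order is then the logarithm of a ratio of mean rates over the logarithm of the ratio of charges, and at equal Xp the ratio of times gives the ratio of mean rates. She took Xa first. The violet run reached 0.050 M at 78 s. By interpolation the red run needed 58.3 s, less time, with twice the Xa. She read a mean order of 0.420 over that doubling.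

A member asked that Xc be read next. The violet run reached 0.070 M at 110 s, and the amber run reached it sooner, at 39.3 s. The logarithm of that time ratio is 0.447, and that of the [Xc] ratio is 0.467, so the order reads 0.956. The secretary replied that the scatter moves the amber time by about 1.82 s, which is worth 0.0420 in the order. The meeting took the exponent as one.

The grey run has the violet charge and runs to 480 s. That is 3.60 M·s on the catalyst clock, [Xc] times elapsed time. With one Xa charge and exponent one, flasks at equal clock hold equal Xp. The amber run shows that clock at 164 s, between its last two readings, where interpolation gives 218 mM. The meeting committed to 87.1 % of the charge for the grey run, with a reading scatter of 1.20 %.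

The forecast, which spoke of “a saturating picture”, stood a little apart from these figures, at 0.38 and 0.9 for the orders and 88 % for the grey run.

The simulation gives 0.40 and 1.0 for the orders and 89.2 % for the grey run.

    Xc + Xa ⇌ Xc.Xa, settled at all times (7.630 /M)
    Xc.Xa → Xp + Xc (0.2870 /s)
    2 Xa ⇌ Xa2, settled at all times (26.30 /M)

The grey reckoning lies 2.1 percentage points under that result. On the same clock, the violet run reached half its Xa at 1.58 M·s and the amber run at 1.60 M·s. In the grey run, Xc.Xa turned into Xp and Xc with constant 0.287 /s, while Xa and Xc stood in fast balance with Xc.Xa, and Xa with Xa2. By 480 s that step had made 223 mM of Xp, which is 89.2 % of the Xa charged.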